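**Retrosynthetic overview**
- Target 20 ← 19 ← 18 ← 17 ← 16: debenzylation, acetylation of C1–OH and reduction of the ring-B lactone carbon C8 to CH2 lead back to the bicyclic lactone 16.
- Key disconnection: ring A of 16 is the three-atom unit C2–O3–C4 laid across the C1–C5 ring-fusion bond. It is cut as the [3+2] adduct of the carbonyl ylide ArCH=O(+)–CH2(−) (15) with the C1=C5 alkene of butenolide 11, in which C1 already bears its oxygen and ring B already holds C6.
- 11 ← 10 ← 7: enol acetate of the isotetronic acid, obtained by ozonolysis of an α-methylene lactone; 7 comes from catalytic asymmetric 2-(ethoxycarbonyl)allylation of O-benzylvanillin 3, which sets C6.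
- Ylide precursor 14 ← acetal 13 ← 3 + (trimethylsilyl)methanol 12.
- Ring order: ring B first (as lactone, step 2), ring A second (step 7); the oxidation level at C8 is adjusted last.

Key step: step 7

Remark (assumption): core numbering is C1 (oxygen-bearing bridgehead), C2 (ArCH on C1), O3, C4, C5 (H bridgehead), C6 (ArCH on C5), O7, C8 (on C1); Ar = 4-benzyloxy-3-methoxyphenyl until step 11; in step 2 the ligand antipode that gives Si-face allyl transfer is assumed.

**Route**

Step 1
Reactants: 1 vanillin; 2 benzyl bromide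
Product: 3 4-benzyloxy-3-methoxybenzaldehyde
Conditions: K2CO3, DMF, rt
Reagents that add atoms: none
Why: Williamson ether synthesis of the phenoxide with a benzylic bromide gives a phenol protecting group that should survive the fluoride, hydride and Lewis-acid steps.

Step 2
Reactants: 3 4-benzyloxy-3-methoxybenzaldehyde; 4 ethyl 2-(bromomethyl)acrylate
Product: 7 (S)-5-(4-benzyloxy-3-methoxyphenyl)-3-methylenedihydrofuran-2(3H)-one, via silyl ether 5 (not isolated), via hydroxy ester 6 (not isolated)
Conditions: CrCl2 (10 mol%), chiral 1,8-bis(oxazolinyl)carbazole ligand (11 mol%), Mn powder, TMSCl, Et3N (20 mol%), THF, rt; then 1 M HCl, THF; TsOH (cat.), CH2Cl2, rt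
Reagents that add atoms: none
Why: In this catalytic asymmetric Nozaki–Hiyama–Kishi-type 2-(alkoxycarbonyl)allylation the allylchromium species from 4 adds to the Si face of the aldehyde inside the chiral tridentate ligand sphere and sets C6 as S, Mn and TMSCl turn the chromium over, and the γ-hydroxy ester lactonises under acid to close ring B.

Step 3
Reactants: 7 (S)-5-(4-benzyloxy-3-methoxyphenyl)-3-methylenedihydrofuran-2(3H)-one
Product: 10 (S)-5-(4-benzyloxy-3-methoxyphenyl)-3-hydroxyfuran-2(5H)-one, via ozonide 8 (not isolated), via keto lactone 9 (not isolated)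
Conditions: O3, CH2Cl2, −78 °C (Sudan Red 7B end point); then Me2S, −78 °C → rt
Reagents that add atoms: ozone, O=[O+][O-]
Why: Ozonolysis (Criegee mechanism) of the exocyclic alkene removes the methylene carbon as formaldehyde and the α-keto lactone tautomerises to its conjugated enol with C6 untouched, ozone being dosed to an indicator end point so that the dialkoxyarene is spared.

Step 4
Reactants: 10 (S)-5-(4-benzyloxy-3-methoxyphenyl)-3-hydroxyfuran-2(5H)-one
Product: 11 (S)-5-(4-benzyloxy-3-methoxyphenyl)-2-oxo-2,5-dihydrofuran-3-yl acetate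
Conditions: Ac2O, pyridine, CH2Cl2, 0 °C
Reagents that add atoms: acetic anhydride, CC(=O)OC(C)=O
Why: O-Acylation of the acidic enol hydroxyl with a weak base at low temperature should give the enol acetate without deprotonating the acidic γ-hydrogen at C6.

Step 5
Reactants: 3 4-benzyloxy-3-methoxybenzaldehyde; 12 (trimethylsilyl)methanol
Product: 13 4-benzyloxy-3-methoxybenzaldehyde bis[(trimethylsilyl)methyl] acetal
Conditions: 12 (2.5 equiv), pyridinium p-toluenesulfonate (cat.), cyclohexane, reflux, Dean–Stark
Reagents that add atoms: none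
Why: Acid-catalysed acetalisation with a primary alcohol is driven to completion by azeotropic removal of water.

Step 6
Reactants: 13 4-benzyloxy-3-methoxybenzaldehyde bis[(trimethylsilyl)methyl] acetal
Product: 14 α-chloro-4-benzyloxy-3-methoxybenzyl (trimethylsilyl)methyl ether (racemic, used crude)
Conditions: AcCl (1.1 equiv), SOCl2 (2 mol%), CH2Cl2, 0 °C → rt; volatiles removed in vacuo
Reagents that add atoms: acetyl chloride, CC(Cl)=O
Why: In this acetal to α-chloro ether exchange, acylation of one acetal oxygen expels (trimethylsilyl)methyl acetate and chloride captures the p-alkoxybenzyl-stabilised oxocarbenium ion, the racemic chloride-bearing carbon becoming planar in the ylide.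

Step 7
Reactants: 11 (S)-5-(4-benzyloxy-3-methoxyphenyl)-2-oxo-2,5-dihydrofuran-3-yl acetate; 14 α-chloro-4-benzyloxy-3-methoxybenzyl (trimethylsilyl)methyl ether
Product: 16 (1R,2R,5R,6S)-2,6-bis(4-benzyloxy-3-methoxyphenyl)-8-oxo-3,7-dioxabicyclo[3.3.0]octan-1-yl acetate, via carbonyl ylide 15 (not isolated)
Conditions: 14 (3 equiv), CsF (spray-dried, 4 equiv, added in portions), MeCN, 0 °C → rt
Reagents that add atoms: none
Why: Proposed new method: fluoride attacks silicon of 14, which ionises readily at its p-alkoxybenzylic C–Cl bond, and this 1,3-elimination of Me3SiF and chloride releases the non-stabilised carbonyl ylide 15, which adds as the 4π component across C1=C5 of 11 in a suprafacial [3+2] cycloaddition; the closest known reaction is the same CsF-triggered ylide generation from α-chloroalkyl (trimethylsilyl)methyl ethers followed by addition to acrylates, fumarates, maleates and maleimides, which has not been tried on an α-acyloxy butenolide. Ring A (C1–C2–O3–C4–C5) is closed in this single intermolecular cycloaddition, C4–C5 and C1–C2 forming on the same face (C4–C5 probably in advance), so the A/B fusion can only be cis. C5 and C1 are set by the C6 stereocentre of 11: the ylide approaches the face anti to the C6 aryl group, which puts H-5 cis to that aryl group and the acetate on the convex face. The regiochemistry needed (CH2 to C5, ArCH to C1) follows from matched polarisation, the ylide carrying its negative charge on the unsubstituted terminus because the p-alkoxyaryl group stabilises cationic character at ArCH, and the butenolide being electrophilic at its β-carbon C5. C2 is set by ylide geometry and approach mode: the E ylide (aryl anti to CH2) reacting with its oxygen over the open C5–H/C1–O edge, not over ring B whose C6–H points into the reacting face, places the aryl group on the convex face cis to the acetate as in the target; this is the least secure element, and a C2 epimer would be separated and returned by acid equilibration at the benzylic C2–O3 bond. The selectivity the step needs beyond this is chemoselectivity for silicon over the enol acetate and the acidic C6–H, which is served by keeping CsF heterogeneous and adding it in portions to a solution that already holds excess 14.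

Step 8
Reactants: 16 (1R,2R,5R,6S)-2,6-bis(4-benzyloxy-3-methoxyphenyl)-8-oxo-3,7-dioxabicyclo[3.3.0]octan-1-yl acetate
Product: 17 (1R,2R,5R,6S)-2,6-bis(4-benzyloxy-3-methoxyphenyl)-3,7-dioxabicyclo[3.3.0]octane-1,8-diol (lactol, both C8 anomers)
Conditions: i-Bu2AlH (3.5 equiv), CH2Cl2, −78 °C; MeOH quench at −78 °C, then aq. potassium sodium tartrate
Reagents that add atoms: none
Why: Hydride reduction at −78 °C should stop at the aluminium hemiacetal of the lactone, giving the lactol on work-up, while the same reagent removes the C1 acetate by addition to its carbonyl, and only the inconsequential anomeric centre C8 is new.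

Step 9
Reactants: 17 (1R,2R,5R,6S)-2,6-bis(4-benzyloxy-3-methoxyphenyl)-3,7-dioxabicyclo[3.3.0]octane-1,8-diol
Product: 18 (1S,2R,5R,6S)-2,6-bis(4-benzyloxy-3-methoxyphenyl)-3,7-dioxabicyclo[3.3.0]octan-1-ol (di-O-benzyl-1-hydroxypinoresinol)
Conditions: Et3SiH (3 equiv), BF3·OEt2 (2 equiv), CH2Cl2, −78 → −40 °C; aq. NaHCO3
Reagents that add atoms: none
Why: In this ionic hydrogenation BF3 ionises the anomeric hydroxyl to the ring-B oxocarbenium ion at C8 and the silane reduces it to CH2, a lactol deoxygenation used on 2,6-diaryl furofuran lactols and run cold so that the benzylic C2–O3 and C6–O7 bonds stay closed.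

Step 10
Reactants: 18 (1S,2R,5R,6S)-2,6-bis(4-benzyloxy-3-methoxyphenyl)-3,7-dioxabicyclo[3.3.0]octan-1-ol
Product: 19 (1S,2R,5R,6S)-2,6-bis(4-benzyloxy-3-methoxyphenyl)-3,7-dioxabicyclo[3.3.0]octan-1-yl acetate
Conditions: Ac2O (5 equiv), Et3N, DMAP (0.5 equiv), CH2Cl2, rt → 40 °C
Reagents that add atoms: acetic anhydride, CC(=O)OC(C)=O
Why: DMAP-catalysed acyl transfer through the N-acetylpyridinium ion is the standard way to acylate a hindered tertiary alcohol, and 18 has no other free hydroxyl.

Step 11
Reactants: 19 (1S,2R,5R,6S)-2,6-bis(4-benzyloxy-3-methoxyphenyl)-3,7-dioxabicyclo[3.3.0]octan-1-yl acetate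
Product: 20 (1S,2R,5R,6S)-2,6-bis(4-hydroxy-3-methoxyphenyl)-3,7-dioxabicyclo[3.3.0]octan-1-yl acetate (1-acetoxypinoresinol)
Conditions: H2 (1 atm), 10% Pd/C, EtOAc, rt; stopped at full debenzylation
Reagents that add atoms: none
Why: Hydrogenolysis of aryl benzyl ethers over Pd/C in a neutral aprotic solvent is much faster than cleavage of the dialkyl benzylic C–O bonds of the furofuran and should leave the tertiary acetate and all four stereocentres intact.

**Compound list**

1 | vanillin (4-hydroxy-3-methoxybenzaldehyde) | COc1cc(C=O)ccc1O | starting material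
2 | benzyl bromide | BrCc1ccccc1 | starting material
3 | 4-benzyloxy-3-methoxybenzaldehyde | COc1cc(C=O)ccc1OCc1ccccc1 | intermediate
4 | ethyl 2-(bromomethyl)acrylate | CCOC(=O)C(=C)CBr | starting material
5 | ethyl (S)-4-(4-benzyloxy-3-methoxyphenyl)-2-methylene-4-(trimethylsilyloxy)butanoate (silyl ether) | COc1cc([C@H](CC(=C)C(=O)OCC)O[Si](C)(C)C)ccc1OCc1ccccc1 | intermediate
6 | ethyl (S)-4-(4-benzyloxy-3-methoxyphenyl)-4-hydroxy-2-methylenebutanoate (hydroxy ester) | COc1cc([C@H](CC(=C)C(=O)OCC)O)ccc1OCc1ccccc1 | intermediate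
7 | (S)-5-(4-benzyloxy-3-methoxyphenyl)-3-methylenedihydrofuran-2(3H)-one | COc1cc([C@H]2OC(=O)C(=C)C2)ccc1OCc1ccccc1 | intermediate
8 | spiro-1,2,4-trioxolane (ozonide) of 7, mixture at the spiro carbon | COc1cc([C@H]2OC(=O)C3(OCOO3)C2)ccc1OCc1ccccc1 | intermediate
9 | (S)-5-(4-benzyloxy-3-methoxyphenyl)dihydrofuran-2,3-dione (keto lactone) | COc1cc([C@H]2OC(=O)C(=O)C2)ccc1OCc1ccccc1 | intermediate
10 | (S)-5-(4-benzyloxy-3-methoxyphenyl)-3-hydroxyfuran-2(5H)-one | COc1cc([C@H]2OC(=O)C(O)=C2)ccc1OCc1ccccc1 | intermediate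
11 | (S)-5-(4-benzyloxy-3-methoxyphenyl)-2-oxo-2,5-dihydrofuran-3-yl acetate | COc1cc([C@H]2OC(=O)C(OC(C)=O)=C2)ccc1OCc1ccccc1 | intermediate
12 | (trimethylsilyl)methanol | C[Si](C)(C)CO | starting material
13 | 4-benzyloxy-3-methoxybenzaldehyde bis[(trimethylsilyl)methyl] acetal | COc1cc(C(OC[Si](C)(C)C)OC[Si](C)(C)C)ccc1OCc1ccccc1 | intermediate
14 | α-chloro-4-benzyloxy-3-methoxybenzyl (trimethylsilyl)methyl ether, racemic | COc1cc(C(Cl)OC[Si](C)(C)C)ccc1OCc1ccccc1 | intermediate
15 | carbonyl ylide, (4-benzyloxy-3-methoxybenzylidene)oxonium methylide | COc1cc(C=[O+][CH2-])ccc1OCc1ccccc1 | intermediate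
16 | (1R,2R,5R,6S)-2,6-bis(4-benzyloxy-3-methoxyphenyl)-8-oxo-3,7-dioxabicyclo[3.3.0]octan-1-yl acetate (cis-fused, both aryl groups exo) | COc1cc([C@H]2OC(=O)[C@]3(OC(C)=O)[C@@H](c4ccc(OCc5ccccc5)c(OC)c4)OC[C@H]23)ccc1OCc1ccccc1 | intermediate
17 | (1R,2R,5R,6S)-2,6-bis(4-benzyloxy-3-methoxyphenyl)-3,7-dioxabicyclo[3.3.0]octane-1,8-diol (lactol, C8 anomers) | COc1cc([C@H]2OC(O)[C@]3(O)[C@@H](c4ccc(OCc5ccccc5)c(OC)c4)OC[C@H]23)ccc1OCc1ccccc1 | intermediate
18 | (1S,2R,5R,6S)-2,6-bis(4-benzyloxy-3-methoxyphenyl)-3,7-dioxabicyclo[3.3.0]octan-1-ol | COc1cc([C@H]2OC[C@]3(O)[C@@H](c4ccc(OCc5ccccc5)c(OC)c4)OC[C@H]23)ccc1OCc1ccccc1 | intermediate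
19 | (1S,2R,5R,6S)-2,6-bis(4-benzyloxy-3-methoxyphenyl)-3,7-dioxabicyclo[3.3.0]octan-1-yl acetate | COc1cc([C@H]2OC[C@]3(OC(C)=O)[C@@H](c4ccc(OCc5ccccc5)c(OC)c4)OC[C@H]23)ccc1OCc1ccccc1 | intermediate
20 | 1-acetoxypinoresinol, (1S,2R,5R,6S)-2,6-bis(4-hydroxy-3-methoxyphenyl)-3,7-dioxabicyclo[3.3.0]octan-1-yl acetate | COc1cc([C@H]2OC[C@]3(OC(C)=O)[C@@H](c4ccc(O)c(OC)c4)OC[C@H]23)ccc1O | target

**Step count**

Total steps: 11. Longest linear sequence: 9 (steps 1, 2, 3, 4, 7, 8, 9, 10, 11).

**Steps most likely to fail**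

1. Step 7 (ring-A cycloaddition).
 - What may go wrong: the short-lived ylide may dimerise or close to the aryl oxirane faster than it adds to the hindered, acetoxy-substituted alkene. Fluoride may strip the enol acetate or deprotonate C6, with loss of enantiopurity. The aryl group at C2 may end up mainly on the concave face.
 - Fallback (known reactions only), setting out from 10 and coming back at 17: the C1 oxygen is taken off before the cycloaddition and put back after it.
 - 10 is triflated (Tf2O, 2,6-lutidine, CH2Cl2, −78 °C) to the enol triflate (S)-5-(4-benzyloxy-3-methoxyphenyl)-2-oxo-2,5-dihydrofuran-3-yl trifluoromethanesulfonate F1. Palladium-catalysed hydride transfer (Pd(PPh3)4, Bu3SnH, LiCl, THF) then gives the plain butenolide (S)-5-(4-benzyloxy-3-methoxyphenyl)furan-2(5H)-one F2.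
 - F2 is a simple γ-substituted enoate of the class already known to take up these ylides. With 14 and CsF in MeCN it should give, anti to the aryl group, the cis-fused furofuranone (1S,2S,5R,6S)-2,6-bis(4-benzyloxy-3-methoxyphenyl)-3,7-dioxabicyclo[3.3.0]octan-8-one F3.
 - Deprotonation at C1 (KN(SiMe3)2, THF, −78 °C) gives an enolate whose β-oxygen O3 is held nearly in the enolate plane, so elimination should be slow. Oxidation with 2-(phenylsulfonyl)-3-phenyloxaziridine, which can only arrive on the convex face, gives the tertiary alcohol (1R,2R,5R,6S)-1-hydroxy-2,6-bis(4-benzyloxy-3-methoxyphenyl)-3,7-dioxabicyclo[3.3.0]octan-8-one F4.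
 - Reduction of F4 with i-Bu2AlH at −78 °C gives 17.

2. Step 9 (lactol deoxygenation).
 - What may go wrong: the Lewis acid may ionise the p-alkoxybenzylic C2–O3 or C6–O7 bond instead of, or as well as, the anomeric C8–OH, which sits next to the oxygenated C1. That would lead to epimerisation at C2 or C6, or to silane reduction with ring opening.
 - Fallback, setting out from 16 and coming back at 18: ring B is reclosed by O-alkylation under basic conditions instead of hydride delivery to a cation.
 - LiAlH4 (THF, 0 °C) reduces the lactone and the acetate of 16 to the triol (2R,3S,4R)-2-(4-benzyloxy-3-methoxyphenyl)-4-[(S)-(4-benzyloxy-3-methoxyphenyl)(hydroxy)methyl]-3-(hydroxymethyl)oxolan-3-ol F5.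
 - Tin-mediated selective sulfonylation of the primary hydroxyl of the C1/C8 1,2-diol (TsCl, Et3N, Bu2SnO cat., CH2Cl2) gives the mono-tosylate {(2R,3S,4R)-2-(4-benzyloxy-3-methoxyphenyl)-4-[(S)-(4-benzyloxy-3-methoxyphenyl)(hydroxy)methyl]-3-hydroxyoxolan-3-yl}methyl 4-methylbenzenesulfonate F6.
 - K2CO3 in MeOH lets the C6 alkoxide displace the tosylate at C8 in a 5-exo-tet closure that leaves the C6–O bond, and so the C6 configuration, untouched, giving 18. The process to watch is competing attack of the neighbouring C1 hydroxyl on C8.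

3. Step 2 (asymmetric allylation).
 - What may go wrong: slow turnover with the electron-rich aldehyde (pinacol coupling competing) or insufficient facial discrimination, which would lower the enantiopurity of everything downstream.
 - Fallback, setting out from 3 and 4 and coming back at 7: the stereocentre is set by ketone reduction instead of C–C bond formation.
 - Zinc-mediated Barbier allylation (Zn, aq. NH4Cl, THF) gives racemic ethyl 4-(4-benzyloxy-3-methoxyphenyl)-4-hydroxy-2-methylenebutanoate F7.
 - MnO2 (CH2Cl2) oxidises the benzylic alcohol to the aryl ketone ethyl 4-(4-benzyloxy-3-methoxyphenyl)-2-methylene-4-oxobutanoate F8. It is kept neutral to avoid migration of the alkene into conjugation.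
 - Corey–Bakshi–Shibata reduction ((R)-2-methyl-CBS-oxazaborolidine cat., catecholborane, toluene, −78 °C) delivers hydride to give the (S)-alcohol 6, which lactonises with TsOH to 7.

**Further compounds**

F1 | step 7 | (S)-5-(4-benzyloxy-3-methoxyphenyl)-2-oxo-2,5-dihydrofuran-3-yl trifluoromethanesulfonate | COc1cc([C@H]2OC(=O)C(OS(=O)(=O)C(F)(F)F)=C2)ccc1OCc1ccccc1
F2 | step 7 | (S)-5-(4-benzyloxy-3-methoxyphenyl)furan-2(5H)-one | COc1cc([C@H]2OC(=O)C=C2)ccc1OCc1ccccc1
F3 | step 7 | (1S,2S,5R,6S)-2,6-bis(4-benzyloxy-3-methoxyphenyl)-3,7-dioxabicyclo[3.3.0]octan-8-one | COc1cc([C@H]2OC(=O)[C@@H]3[C@@H](c4ccc(OCc5ccccc5)c(OC)c4)OC[C@H]23)ccc1OCc1ccccc1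
F4 | step 7 | (1R,2R,5R,6S)-1-hydroxy-2,6-bis(4-benzyloxy-3-methoxyphenyl)-3,7-dioxabicyclo[3.3.0]octan-8-one | COc1cc([C@H]2OC(=O)[C@]3(O)[C@@H](c4ccc(OCc5ccccc5)c(OC)c4)OC[C@H]23)ccc1OCc1ccccc1
F5 | step 9 | (2R,3S,4R)-2-(4-benzyloxy-3-methoxyphenyl)-4-[(S)-(4-benzyloxy-3-methoxyphenyl)(hydroxy)methyl]-3-(hydroxymethyl)oxolan-3-ol | COc1cc([C@@H](O)[C@H]2CO[C@H](c3ccc(OCc4ccccc4)c(OC)c3)[C@@]2(O)CO)ccc1OCc1ccccc1
F6 | step 9 | {(2R,3S,4R)-2-(4-benzyloxy-3-methoxyphenyl)-4-[(S)-(4-benzyloxy-3-methoxyphenyl)(hydroxy)methyl]-3-hydroxyoxolan-3-yl}methyl 4-methylbenzenesulfonate | COc1cc([C@@H](O)[C@H]2CO[C@H](c3ccc(OCc4ccccc4)c(OC)c3)[C@@]2(O)COS(=O)(=O)c2ccc(C)cc2)ccc1OCc1ccccc1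
F7 | step 2 | racemic ethyl 4-(4-benzyloxy-3-methoxyphenyl)-4-hydroxy-2-methylenebutanoate | CCOC(=O)C(=C)CC(O)c1ccc(OCc2ccccc2)c(OC)c1
F8 | step 2 | ethyl 4-(4-benzyloxy-3-methoxyphenyl)-2-methylene-4-oxobutanoate | CCOC(=O)C(=C)CC(=O)c1ccc(OCc2ccccc2)c(OC)c1
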